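**Strategy.** Ring B, the hydroxyquinone (C1′ on chroman C3, C2′=O, C3′ prenyl, C4′–OH, C5′=O, C6′–H), is built last from a strained four-membered ring. The 1,3-dioxygenated C2′–C3′(prenyl)–C4′ unit plus C1′ is a 3-ethoxy-2-prenylcyclobutenone carrying the (3R)-chroman on its sp3 carbon. The unsubstituted C5′–C6′ edge is an α-oxygenated vinyllithium. Addition of 5,6-dihydro-1,4-dioxin-2-yllithium to the carbonyl (C4′–C5′), oxy-anion-driven 4π opening of the cyclobutene, 6π closure (C6′–C1′) and loss of the glycol arm should give the trioxygenated arene in one operation. (NH4)2Ce(NO3)6 then unveils the quinone. The stereocentre comes from asymmetric hydrogenation of a Stobbe half-ester.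

Key step: step 11

Assumptions: compounds 1, 2, 6, 13 (solution in hexanes) and 19 are taken as commercial. The (S,S)-Et-DuPhos ligand is assumed to give the R acid in step 5, by analogy with related alkylidenesuccinate half-esters; the antipodal ligand is used if the sense is reversed.

**Step 1**
Reactants: 1 2,4,6-trihydroxybenzaldehyde; 2 prenyl bromide (1-bromo-3-methylbut-2-ene)
Product: 3 2,4,6-trihydroxy-3-(3-methylbut-2-en-1-yl)benzaldehyde
Conditions: 2 (1.0 equiv), 10% aq. KOH, 0 °C → rt; then cold dilute HCl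
Reagents that add atoms: none
Why: C-alkylation of the phloroglucinol-type phenoxide, in which the two free ring positions are equivalent so that mono-C-prenylation should give a single regioisomer while the limiting bromide curbs bis- and O-alkylation.

**Step 2**
Reactants: 3
Product: 4 2-hydroxy-4,6-bis(methoxymethoxy)-3-(3-methylbut-2-en-1-yl)benzaldehyde
Conditions: MOMCl (2.2 equiv), i-Pr2NEt, CH2Cl2, 0 °C → rt
Reagents that add atoms: chloromethyl methyl ether, COCCl
Why: Williamson-type acetal formation in which the para hydroxyl and then the less hindered ortho hydroxyl should react, leaving free the hydroxyl that is flanked by formyl and prenyl and hydrogen-bonded to the carbonyl.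

**Step 3**
Reactants: 4
Product: 5 2-methoxy-4,6-bis(methoxymethoxy)-3-(3-methylbut-2-en-1-yl)benzaldehyde
Conditions: MeI, K2CO3, DMF, 40 °C
Reagents that add atoms: iodomethane, CI
Why: Williamson methylation of the one remaining phenol, which fixes the methoxy group between the formyl carbon and the prenyl group as required for C5-OMe/C6-prenyl of ring A.

**Step 4**
Reactants: 5; 6 dimethyl succinate
Product: 7 (3E)-3-(methoxycarbonyl)-4-[2-methoxy-4,6-bis(methoxymethoxy)-3-(3-methylbut-2-en-1-yl)phenyl]but-3-enoic acid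
Conditions: 6 (2 equiv), KOt-Bu, t-BuOH, 60 °C; then cold 1 M HCl to pH 3
Reagents that add atoms: none
Why: Stobbe condensation (aldol addition, lactonisation to the paraconate and E1cB ring opening), which should deliver the half-ester with the aryl group trans to the conjugated ester and with the two carboxyl groups already differentiated.

**Step 5**
Reactants: 7
Product: 8 (3R)-3-(methoxycarbonyl)-4-[2-methoxy-4,6-bis(methoxymethoxy)-3-(3-methylbut-2-en-1-yl)phenyl]butanoic acid
Conditions: [Rh(cod)((S,S)-Et-DuPhos)]BF4 (1 mol%), H2 (5 bar), Et3N (1 equiv), MeOH, rt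
Reagents that add atoms: none
Why: Carboxylate-directed asymmetric hydrogenation of an itaconate-type half-ester, in which the chiral bisphospholane–rhodium catalyst selects the alkene face and so sets the future chroman C3 as R, while the unfunctionalised prenyl alkene should not be reduced.

**Step 6**
Reactants: 8
Product: 10 (4R)-4-{[4,6-dihydroxy-2-methoxy-3-(3-methylbut-2-en-1-yl)phenyl]methyl}oxolan-2-one, via hydroxy acid 9 (not isolated)
Conditions: LiBH4, THF, 0 → 40 °C; then 3 M HCl, MeOH, 40 °C
Reagents that add atoms: none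
Why: Chemoselective borohydride reduction of the ester beside the unreactive lithium carboxylate, followed by acid-promoted lactonisation and acetal cleavage of both MOM ethers in the same pot, with the stereocentre untouched.

**Step 7**
Reactants: 10
Product: 11 2-[(3R)-7-hydroxy-5-methoxy-6-(3-methylbut-2-en-1-yl)-3,4-dihydro-2H-chromen-3-yl]acetic acid
Conditions: Cs2CO3, DMF (0.02 M), 110 °C; then 1 M HCl
Reagents that add atoms: none
Why: Intramolecular SN2 O-alkylation of the ortho phenoxide at the lactone O–CH2 carbon (alkyl–oxygen cleavage, 6-exo-tet), which should close the chroman and release the carboxylate irreversibly, only the ortho phenoxide being able to reach.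

**Step 8**
Reactants: 11
Product: 12 tert-butyldimethylsilyl 2-[(3R)-7-(tert-butyldimethylsilyloxy)-5-methoxy-6-(3-methylbut-2-en-1-yl)-3,4-dihydro-2H-chromen-3-yl]acetate
Conditions: TBSCl (2.4 equiv), imidazole, DMF, rt
Reagents that add atoms: tert-butyldimethylsilyl chloride, CC(C)(C)[Si](C)(C)Cl
Why: Silylation of both the phenol and the acid, which protects ring A and provides a silyl ester that can be turned into the acid chloride under neutral conditions.

**Step 9**
Reactants: 13 ethoxyacetylene; 2 prenyl bromide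
Product: 15 1-ethoxy-5-methylhex-4-en-1-yne, via lithium ethoxyacetylide 14 (not isolated)
Conditions: n-BuLi, THF, −78 °C; then 2, HMPA, −78 °C → rt
Reagents that add atoms: none
Why: SN2 alkylation of the lithium alkoxyacetylide with the allylic bromide, which places the prenyl group on the nucleophilic alkyne carbon of the ynol ether.

**Step 10**
Reactants: 12; 15
Product: 18 4-[(3R)-7-(tert-butyldimethylsilyloxy)-5-methoxy-6-(3-methylbut-2-en-1-yl)-3,4-dihydro-2H-chromen-3-yl]-3-ethoxy-2-(3-methylbut-2-en-1-yl)cyclobut-2-en-1-one (both epimers at the ring sp3 carbon), via acid chloride 16 (not isolated), via ketene 17 (not isolated)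
Conditions: (COCl)2, cat. DMF, CH2Cl2, 0 °C → rt, evaporate; then 15 (2 equiv), Et3N (slow addition), CH2Cl2, rt
Reagents that add atoms: none
Why: Conversion of the silyl ester into the acid chloride, dehydrochlorination to the aldoketene and regioselective ketene–ynol ether [2+2] cycloaddition (ketene carbonyl carbon to the prenyl-bearing alkyne carbon), the new ring stereocentre forming as a mixture that step 11 erases.

**Step 11**
Reactants: 18; 19 2,3-dihydro-1,4-dioxine
Product: 24 3-ethoxy-6-(2-hydroxyethoxy)-2-(3-methylbut-2-en-1-yl)-4-[(3R)-7-(tert-butyldimethylsilyloxy)-5-methoxy-6-(3-methylbut-2-en-1-yl)-3,4-dihydro-2H-chromen-3-yl]phenol, via dioxenyllithium 20 (not isolated), via cyclobutenolate 21 (not isolated), via oxidotriene 22 (not isolated), via cyclohexadienolate 23 (not isolated)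
Conditions: 19 (1.5 equiv), t-BuLi (1.3 equiv), THF, −30 → 0 °C; then 18, −78 °C → rt (40 °C if needed); aq. NH4Cl
Reagents that add atoms: none
Why: 1,2-Addition of the α-oxygenated vinyllithium to the cyclobutenone carbonyl forms C4′–C5′, the cyclobutenolate opens by oxy-anion-accelerated conrotatory 4π electrocyclic ring opening (strain release), and the 3-oxidotriene closes ring B by thermal disrotatory 6π electrocyclisation, forming C6′–C1′. E1cB loss of the glycol oxygen from C6′ of the cyclohexadienolate and tautomerisation of C1′–H then aromatise the ring, so no oxidant is needed. The closest known reaction type is the ring expansion of cyclobutenones to cyclohexenones or phenols by alkenyllithium addition, related to the thermal ring expansion of 4-alkenyl-4-hydroxycyclobutenones. No stereocentre is created in the product, since the sp3 centres at C1′, C4′ and C6′ are transient and chroman C3 is a spectator. The step needs carbonyl addition instead of enolisation and a triene whose central alkene holds the dioxenyl group cis to C2′; the first is secured by the low acidity of the ring C–H (its enolate would be a cyclobutadiene-type anion), the second by the strong outward torquoselectivity of the oxido group. The chroman-bearing terminus may rotate inward from the major adduct, but the oxidotriene is a dienolate whose terminal geometry can equilibrate, and both geometries converge on the same arene.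

**Step 12**
Reactants: 24
Product: 25 2-hydroxy-3-(3-methylbut-2-en-1-yl)-5-[(3R)-7-(tert-butyldimethylsilyloxy)-5-methoxy-6-(3-methylbut-2-en-1-yl)-3,4-dihydro-2H-chromen-3-yl]cyclohexa-2,5-diene-1,4-dione
Conditions: (NH4)2Ce(NO3)6 (2.2 equiv), MeCN/H2O, −10 → 0 °C
Reagents that add atoms: water, O
Why: Oxidative dealkylation of the para-dialkoxyphenol (electron transfer, ipso attack of water, loss of ethanol and ethylene glycol) to the 2-hydroxy-1,4-benzoquinone, ring B being by far the most easily oxidised arene while silylated ring A and the prenyl groups should be spared.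

**Step 13**
Reactants: 25
Product: 26 2-hydroxy-5-[(3R)-7-hydroxy-5-methoxy-6-(3-methylbut-2-en-1-yl)-3,4-dihydro-2H-chromen-3-yl]-3-(3-methylbut-2-en-1-yl)cyclohexa-2,5-diene-1,4-dione (target)
Conditions: Bu4NF, AcOH (1:1), THF, 0 °C
Reagents that add atoms: none
Why: Fluoride-mediated cleavage of the aryl silyl ether, buffered with acetic acid so that the hydroxyquinone is not exposed to strong base, which should give the target with C3 unchanged.

**Compound list**

1 | 2,4,6-trihydroxybenzaldehyde | O=Cc1c(O)cc(O)cc1O | starting material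
2 | prenyl bromide | CC(C)=CCBr | starting material
3 | 2,4,6-trihydroxy-3-(3-methylbut-2-en-1-yl)benzaldehyde | O=Cc1c(O)cc(O)c(CC=C(C)C)c1O | intermediate
4 | 2-hydroxy-4,6-bis(methoxymethoxy)-3-(3-methylbut-2-en-1-yl)benzaldehyde | O=Cc1c(OCOC)cc(OCOC)c(CC=C(C)C)c1O | intermediate
5 | 2-methoxy-4,6-bis(methoxymethoxy)-3-(3-methylbut-2-en-1-yl)benzaldehyde | O=Cc1c(OCOC)cc(OCOC)c(CC=C(C)C)c1OC | intermediate
6 | dimethyl succinate | COC(=O)CCC(=O)OC | starting material
7 | (3E)-3-(methoxycarbonyl)-4-arylbut-3-enoic acid (aryl = 2-methoxy-4,6-bis(methoxymethoxy)-3-prenylphenyl) | OC(=O)C/C(=C\c1c(OCOC)cc(OCOC)c(CC=C(C)C)c1OC)C(=O)OC | intermediate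
8 | (3R)-3-(methoxycarbonyl)-4-arylbutanoic acid (same aryl) | COCOc1cc(OCOC)c(CC=C(C)C)c(OC)c1C[C@H](CC(=O)O)C(=O)OC | intermediate
9 | (3R)-3-(hydroxymethyl)-4-arylbutanoic acid (same aryl; formed as its lithium salt) | COCOc1cc(OCOC)c(CC=C(C)C)c(OC)c1C[C@H](CC(=O)O)CO | intermediate
10 | (4R)-4-{[4,6-dihydroxy-2-methoxy-3-(3-methylbut-2-en-1-yl)phenyl]methyl}oxolan-2-one | COc1c(CC=C(C)C)c(O)cc(O)c1C[C@@H]1CC(=O)OC1 | intermediate
11 | 2-[(3R)-7-hydroxy-5-methoxy-6-prenylchroman-3-yl]acetic acid | COc1c(CC=C(C)C)c(O)cc2c1C[C@H](CC(=O)O)CO2 | intermediate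
12 | tert-butyldimethylsilyl 2-[(3R)-7-(tert-butyldimethylsilyloxy)-5-methoxy-6-prenylchroman-3-yl]acetate | COc1c(CC=C(C)C)c(O[Si](C)(C)C(C)(C)C)cc2c1C[C@H](CC(=O)O[Si](C)(C)C(C)(C)C)CO2 | intermediate
13 | ethoxyacetylene | CCOC#C | starting material
14 | lithium ethoxyacetylide | CCOC#C[Li] | intermediate
15 | 1-ethoxy-5-methylhex-4-en-1-yne | CCOC#CCC=C(C)C | intermediate
16 | 2-[(3R)-7-(tert-butyldimethylsilyloxy)-5-methoxy-6-prenylchroman-3-yl]acetyl chloride | COc1c(CC=C(C)C)c(O[Si](C)(C)C(C)(C)C)cc2c1C[C@H](CC(=O)Cl)CO2 | intermediate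
17 | 2-[(3R)-7-(tert-butyldimethylsilyloxy)-5-methoxy-6-prenylchroman-3-yl]ethen-1-one (ketene) | COc1c(CC=C(C)C)c(O[Si](C)(C)C(C)(C)C)cc2c1C[C@H](C=C=O)CO2 | intermediate
18 | 4-[(3R)-chroman-3-yl]-3-ethoxy-2-prenylcyclobut-2-en-1-one (chroman as in 12; ring sp3 carbon unassigned) | COc1c(CC=C(C)C)c(O[Si](C)(C)C(C)(C)C)cc2c1C[C@H](C1C(=O)C(CC=C(C)C)=C1OCC)CO2 | intermediate
19 | 2,3-dihydro-1,4-dioxine | C1=COCCO1 | starting material
20 | 5,6-dihydro-1,4-dioxin-2-yllithium | [Li]C1=COCCO1 | intermediate
21 | lithium 1-(5,6-dihydro-1,4-dioxin-2-yl)-3-ethoxy-2-prenyl-4-[(3R)-chroman-3-yl]cyclobut-2-en-1-olate | COc1c(CC=C(C)C)c(O[Si](C)(C)C(C)(C)C)cc2c1C[C@H](C1C(OCC)=C(CC=C(C)C)C1(O[Li])C1=COCCO1)CO2 | intermediate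
22 | lithium 3-oxidotriene (dioxenyl cis to C2′ across C3′=C4′; terminal geometry unassigned) | COc1c(CC=C(C)C)c(O[Si](C)(C)C(C)(C)C)cc2c1C[C@H](C=C(OCC)/C(CC=C(C)C)=C(/O[Li])C1=COCCO1)CO2 | intermediate
23 | lithium dioxane-fused cyclohexadienolate (C1′ and C6′ sp3, unassigned) | COc1c(CC=C(C)C)c(O[Si](C)(C)C(C)(C)C)cc2c1C[C@H](C1C(OCC)=C(CC=C(C)C)C(O[Li])=C3OCCOC13)CO2 | intermediate
24 | 3-ethoxy-6-(2-hydroxyethoxy)-2-prenyl-4-[(3R)-7-(tert-butyldimethylsilyloxy)-5-methoxy-6-prenylchroman-3-yl]phenol | COc1c(CC=C(C)C)c(O[Si](C)(C)C(C)(C)C)cc2c1C[C@H](c1cc(OCCO)c(O)c(CC=C(C)C)c1OCC)CO2 | intermediate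
25 | 2-hydroxy-3-prenyl-5-[(3R)-7-(tert-butyldimethylsilyloxy)-5-methoxy-6-prenylchroman-3-yl]cyclohexa-2,5-diene-1,4-dione | COc1c(CC=C(C)C)c(O[Si](C)(C)C(C)(C)C)cc2c1C[C@H](C1=CC(=O)C(O)=C(CC=C(C)C)C1=O)CO2 | intermediate
26 | 2-hydroxy-5-[(3R)-7-hydroxy-5-methoxy-6-prenylchroman-3-yl]-3-prenylcyclohexa-2,5-diene-1,4-dione | COc1c(CC=C(C)C)c(O)cc2c1C[C@H](C1=CC(=O)C(O)=C(CC=C(C)C)C1=O)CO2 | target

**Step count.** Total: 13 steps. Longest linear sequence: 12 steps (steps 1–8 and 10–13); step 9 is a one-step side branch.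

**Steps most likely to fail**

1. Step 11. Enolisation of the cyclobutenone may compete with carbonyl addition. The triene from the major adduct, with the chroman terminus turned inward, may also close slowly, so that hydrogen shifts or premature protonation (which would give the transposed cyclobutenone on work-up) intervene.
 Fallback (Diels–Alder construction of ring B, forming the same two bonds; sets out from 12, returns at 25, and bypasses step 10 as well):
 - The silyl ester of 12 alone is hydrolysed (AcOH/THF/H2O, rt) to 2-[(3R)-7-(tert-butyldimethylsilyloxy)-5-methoxy-6-prenylchroman-3-yl]acetic acid F1.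
 - Activation with 1,1′-carbonyldiimidazole and crossed Claisen condensation with the lithium enolate of methyl 5-methylhex-4-enoate (LDA, THF, −78 °C) should give the β-keto ester F2.
 - Et3N/Me3SiCl, then LDA/Me3SiCl (THF, −78 °C), should give the 1-methoxy-1,3-bis(trimethylsilyloxy)diene F3.
 - Diels–Alder reaction with but-3-yn-2-one (toluene, 80 °C) joins the nucleophilic terminus C1′ to the alkyne CH and the ketene-acetal carbon C4′ to the acyl-bearing carbon. Acidic work-up (loss of methanol, desilylation) should give the 5′-acetyl-2′,4′-dihydroxyaryl chroman F4.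
 - Dakin oxidation (H2O2, NaOH, degassed THF/H2O, 0 °C) and oxidation of the resulting triol with FeCl3 should give 25. Should the alkaline peroxide also remove the silyl ether, the sequence ends at 26.

2. Step 7. Attack of the phenoxide at the lactone carbonyl (translactonisation) or intermolecular alkylation may outrun the intramolecular alkyl–oxygen cleavage.
 Fallback (ring closure by Mitsunobu etherification; sets out from 10, returns at 11):
 - The lactone 10 is opened with AlMe3/MeNH(OMe)·HCl (CH2Cl2, 0 °C → rt) to the hydroxy N-methoxy-N-methylamide F5.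
 - PPh3/DIAD (THF, 0 °C) closes the chroman through the ortho phenol to the amide F6.
 - KOt-Bu/H2O (THF, rt) hydrolyses the amide to 11.

3. Step 12. Electron-transfer oxidation may spill over to ring A or the prenyl groups, or stop at a partly dealkylated stage.
 Fallback (phenol-directed two-electron oxidation; sets out from 24, returns at 25):
 - PhI(OAc)2 in MeOH (0 °C) should oxidise only the free phenol of ring B. The pendant hydroxyethyl group traps the ortho position, giving the spiro-dioxolane ortho-quinone monoketal F7.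
 - 1 M HCl in THF (rt) hydrolyses the ketal and the vinylogous ethyl ester to 25.

**Further compounds**

F1 | step 11 | 2-[(3R)-7-(tert-butyldimethylsilyloxy)-5-methoxy-6-prenylchroman-3-yl]acetic acid | COc1c(CC=C(C)C)c(O[Si](C)(C)C(C)(C)C)cc2c1C[C@H](CC(=O)O)CO2
F2 | step 11 | methyl 2-{2-[(3R)-7-(tert-butyldimethylsilyloxy)-5-methoxy-6-prenylchroman-3-yl]acetyl}-5-methylhex-4-enoate | COc1c(CC=C(C)C)c(O[Si](C)(C)C(C)(C)C)cc2c1C[C@H](CC(=O)C(CC=C(C)C)C(=O)OC)CO2
F3 | step 11 | 1-methoxy-1,3-bis(trimethylsilyloxy)-2-prenyl-4-[(3R)-chroman-3-yl]buta-1,3-diene (chroman as in 12) | COc1c(CC=C(C)C)c(O[Si](C)(C)C(C)(C)C)cc2c1C[C@H](C=C(O[Si](C)(C)C)C(CC=C(C)C)=C(OC)O[Si](C)(C)C)CO2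
F4 | step 11 | 1-{2,4-dihydroxy-3-prenyl-5-[(3R)-7-(tert-butyldimethylsilyloxy)-5-methoxy-6-prenylchroman-3-yl]phenyl}ethan-1-one | COc1c(CC=C(C)C)c(O[Si](C)(C)C(C)(C)C)cc2c1C[C@H](c1cc(C(C)=O)c(O)c(CC=C(C)C)c1O)CO2
F5 | step 7 | (3R)-4-hydroxy-N-methoxy-N-methyl-3-{[4,6-dihydroxy-2-methoxy-3-prenylphenyl]methyl}butanamide | COc1c(CC=C(C)C)c(O)cc(O)c1C[C@H](CC(=O)N(C)OC)CO
F6 | step 7 | 2-[(3R)-7-hydroxy-5-methoxy-6-prenylchroman-3-yl]-N-methoxy-N-methylacetamide | COc1c(CC=C(C)C)c(O)cc2c1C[C@H](CC(=O)N(C)OC)CO2
F7 | step 12 | spiro-dioxolane ortho-quinone monoketal of 24 (8-ethoxy-7-prenyl-9-[(3R)-chroman-3-yl]-1,4-dioxaspiro[4.5]deca-7,9-dien-6-one, chroman as in 12) | COc1c(CC=C(C)C)c(O[Si](C)(C)C(C)(C)C)cc2c1C[C@H](C1=CC3(OCCO3)C(=O)C(CC=C(C)C)=C1OCC)CO2
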